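The 14-membered ring (C1 bears isopropenyl; ketones at C3, C6, C10; E-enoate C12=C13) is opened at C12=C13, C10–C11 and C2–C3, which leaves the oxolan-3-one ring (O, C5, C6, C7, C8) as the core. That ring is disconnected at C7–C8: the C7 methylene is flanked by the C6 carbonyl and by C8, a fully substituted carbon bonded to the ring oxygen, so a rhodium carbenoid at C7 can insert into the C8–H bond of an open-chain ether. In one operation this closes the five-membered ring, makes C7–C8 and creates the quaternary centre with retention. The precursor is a terminal α-alkoxy diazoketone whose ether links two secondary stereocentres, C5 and C8.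

Key step: step 7

Remark (numbering): C1 carries the isopropenyl group, the ring is numbered through the C3 ketone, the ether oxygen bridges C5 and C8, and the methyl ester sits on C12; the target is 1S,5S,8S with an E alkene (CO2Me trans to C14).

Remark (configuration check): 8S corresponds to (S)-butane-1,3-diol carried through with retention; 5S and the (R)-configured iodide 25 (1S once the priorities change in the target) both require the (R)-4-benzyl auxiliary.

Remark (precursor design): the C10 oxygen is carried as a 4-methoxybenzyl (PMB) ether, because a silyl ether 1,3 to the secondary alkoxide could migrate during the Williamson step. The C3 carboxyl is an allyl ester, so that it can be freed at neutral pH without acid (which would strip the PMB ether) or base (which would epimerise C5 or open the oxolanone by β-elimination). All steps after step 7 are run at or near neutrality for the same reason.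

Assumption: the C10 carbinol in 32 is taken on as a mixture of epimers, since step 18 removes this centre.

Step 1
Reactants: 1 (S)-butane-1,3-diol
Product: 2 (S)-4-[(4-methoxybenzyl)oxy]butan-2-ol
Conditions: NaH (1.0 equiv), THF, 0 °C; 4-methoxybenzyl chloride (1.0 equiv), Bu4NI (cat.), 0 °C to rt
Reagents that add atoms: 4-methoxybenzyl chloride, COc1ccc(CCl)cc1
Why: Williamson etherification in which, with one equivalent of base, the less hindered primary alkoxide should be alkylated preferentially, while the purchased stereocentre (future C8) is not involved.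

Step 2
Reactants: 2 (S)-4-[(4-methoxybenzyl)oxy]butan-2-ol; 3 bromoacetic acid
Product: 4 2-{[(2S)-4-[(4-methoxybenzyl)oxy]butan-2-yl]oxy}acetic acid
Conditions: NaH (3 equiv), THF/DMF, 0 °C to rt; then cold dilute HCl to pH 3
Reagents that add atoms: none
Why: Williamson etherification of the secondary sodium alkoxide with sodium bromoacetate, in which the C–O bond at the stereocentre is never broken (retention) and the benzyl-type ether cannot migrate to the alkoxide.

Step 3
Reactants: 4 2-{[(2S)-4-[(4-methoxybenzyl)oxy]butan-2-yl]oxy}acetic acid; 5 (R)-4-benzyloxazolidin-2-one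
Product: 7 (4R)-4-benzyl-3-(2-{[(2S)-4-[(4-methoxybenzyl)oxy]butan-2-yl]oxy}acetyl)oxazolidin-2-one, via mixed pivalic anhydride 6 (not isolated)
Conditions: t-BuCOCl, Et3N, THF, −20 °C; then LiCl, 5, −20 °C to rt
Reagents that add atoms: none
Why: N-acylation of the oxazolidinone through a mixed anhydride, in which the nucleophile should attack the unhindered alkoxyacetyl carbonyl and not the pivaloyl one.

Step 4
Reactants: 7 (4R)-4-benzyl-3-(2-{[(2S)-4-[(4-methoxybenzyl)oxy]butan-2-yl]oxy}acetyl)oxazolidin-2-one; 8 prop-2-en-1-yl bromoacetate (allyl bromoacetate)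
Product: 10 prop-2-en-1-yl (3S)-4-[(4R)-4-benzyl-2-oxooxazolidin-3-yl]-3-{[(2S)-4-[(4-methoxybenzyl)oxy]butan-2-yl]oxy}-4-oxobutanoate, via sodium enolate 9 (not isolated)
Conditions: NaN(SiMe3)2 (1.1 equiv), THF, −78 °C; then 8 (3 equiv), −78 to −45 °C
Reagents that add atoms: none
Why: Evans-type asymmetric alkylation of a glycolate imide, in which the chelated sodium Z-enolate should be alkylated by the reactive α-bromo ester on the face away from the benzyl group of the (R)-auxiliary, setting C5 as S.

Step 5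
Reactants: 10 prop-2-en-1-yl (3S)-4-[(4R)-4-benzyl-2-oxooxazolidin-3-yl]-3-{[(2S)-4-[(4-methoxybenzyl)oxy]butan-2-yl]oxy}-4-oxobutanoate
Product: 12 (2S)-2-{[(2S)-4-[(4-methoxybenzyl)oxy]butan-2-yl]oxy}-4-oxo-4-(prop-2-en-1-yloxy)butanoic acid, via peroxy acid 11 (not isolated)
Conditions: LiOH, H2O2, THF/H2O (3:1), 0 °C; then aq. Na2SO3; dilute HCl to pH 3
Reagents that add atoms: hydrogen peroxide, OO
Why: Hydroperoxide hydrolysis of the imide, which should cleave the activated exocyclic carbonyl faster than the allyl ester at 0 °C and does not enolise the α-alkoxy centre; sulfite then reduces the peroxy acid.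

Step 6
Reactants: 12 (2S)-2-{[(2S)-4-[(4-methoxybenzyl)oxy]butan-2-yl]oxy}-4-oxo-4-(prop-2-en-1-yloxy)butanoic acid
Product: 14 prop-2-en-1-yl (3S)-5-diazo-3-{[(2S)-4-[(4-methoxybenzyl)oxy]butan-2-yl]oxy}-4-oxopentanoate, via mixed carbonic anhydride 13 (not isolated)
Conditions: i-BuOCOCl, N-methylmorpholine, THF, −20 °C; then CH2N2, Et2O, −20 to 0 °C
Reagents that add atoms: diazomethane, C=[N+]=[N-]
Why: Acylation of diazomethane by a mixed carbonic anhydride (the first stage of an Arndt–Eistert sequence) should give the terminal diazoketone without touching C5, the allyl ester or the unactivated alkene.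

Step 7
Reactants: 14 prop-2-en-1-yl (3S)-5-diazo-3-{[(2S)-4-[(4-methoxybenzyl)oxy]butan-2-yl]oxy}-4-oxopentanoate
Product: 15 prop-2-en-1-yl 2-[(2S,5S)-5-{2-[(4-methoxybenzyl)oxy]ethyl}-5-methyl-3-oxooxolan-2-yl]acetate
Conditions: Rh2(OAc)4 (1 mol %), CH2Cl2, rt, slow addition of 14 (final 5 mM)
Reagents that add atoms: none
Why: Rh2(OAc)4 expels N2 from 14 to give an electrophilic rhodium carbenoid at C7, which inserts into the C8–H bond through a concerted three-centre transition state with hydride-like transfer and release of the catalyst. The closest known reaction type is the dirhodium-catalysed intramolecular 1,5 C–H insertion of α-alkoxy diazomethyl ketones next to ether oxygen, an established entry to oxolan-3-ones. The oxolanone closes by C7–C8 bond formation through the five-membered array C7–C6–C5–O–C8, the preferred ring size for carbenoid insertion. C8 becomes the quaternary stereocentre with retention, because the new C–C bond forms on the face from which hydrogen leaves, so the S configuration bought with the diol is copied into the ring; C5 is not involved, and its S configuration from step 4 places the chains on C5 and C8 on opposite faces of the ring. The step needs site selectivity for the C8 methine over the C9 methylene and the C8 methyl (six-membered transition states), the C10 methylene, the allyl alkene and the ester carbonyl oxygen; the adjacent ether oxygen and the tertiary character make C8–H the most hydridic bond within reach, the ring size favours it, and slow addition at high dilution should suppress carbene dimerisation and intermolecular cyclopropanation.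

Step 8
Reactants: 15 prop-2-en-1-yl 2-[(2S,5S)-5-{2-[(4-methoxybenzyl)oxy]ethyl}-5-methyl-3-oxooxolan-2-yl]acetate
Product: 16 2-[(2S,5S)-5-{2-[(4-methoxybenzyl)oxy]ethyl}-5-methyl-3-oxooxolan-2-yl]acetic acid
Conditions: Pd(PPh3)4 (5 mol %), N-methylaniline (3 equiv), THF, rt
Reagents that add atoms: none
Why: Deallylation catalysed by zerovalent palladium (Tsuji–Trost type), in which the π-allyl complex is trapped by the weakly basic aniline, so the acid is freed without epimerising C5, opening the oxolanone or cleaving the PMB ether.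

Step 9
Reactants: 16 2-[(2S,5S)-5-{2-[(4-methoxybenzyl)oxy]ethyl}-5-methyl-3-oxooxolan-2-yl]acetic acid
Product: 17 S-ethyl 2-[(2S,5S)-5-{2-[(4-methoxybenzyl)oxy]ethyl}-5-methyl-3-oxooxolan-2-yl]ethanethioate
Conditions: EtSH, DCC, DMAP (5 mol %), CH2Cl2, 0 °C
Reagents that add atoms: ethanethiol, CCS
Why: Steglich-type carbodiimide thioesterification, in which the thiol should acylate at 0 °C faster than the catalytic base can enolise the oxolanone.

Step 10
Reactants: 5 (R)-4-benzyloxazolidin-2-one; 18 3-methylbut-2-enoyl chloride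
Product: 20 (4R)-4-benzyl-3-(3-methylbut-2-enoyl)oxazolidin-2-one, via lithiated oxazolidinone 19 (not isolated)
Conditions: n-BuLi, THF, −78 °C; then 18, −78 to 0 °C
Reagents that add atoms: none
Why: Standard N-acylation of a lithiated oxazolidinone with an acid chloride.

Step 11
Reactants: 20 (4R)-4-benzyl-3-(3-methylbut-2-enoyl)oxazolidin-2-one; 21 3-iodoprop-1-ene (allyl iodide)
Product: 23 (4R)-4-benzyl-3-[(2R)-2-(prop-1-en-2-yl)pent-4-enoyl]oxazolidin-2-one, via sodium dienolate 22 (not isolated)
Conditions: NaN(SiMe3)2 (1.1 equiv), THF, −78 °C; then 21 (3 equiv), −78 °C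
Reagents that add atoms: none
Why: Deconjugative Evans alkylation, in which γ-deprotonation gives the chelated sodium dienolate and allylation at its α-carbon on the face away from the benzyl group should set the future C1 (2R in 23, 1S in the target).

Step 12
Reactants: 23 (4R)-4-benzyl-3-[(2R)-2-(prop-1-en-2-yl)pent-4-enoyl]oxazolidin-2-one
Product: 24 (2R)-2-(prop-1-en-2-yl)pent-4-en-1-ol
Conditions: LiBH4, H2O (1 equiv), Et2O, 0 °C
Reagents that add atoms: none
Why: Reductive cleavage of the imide with borohydride should release the primary alcohol and the auxiliary at 0 °C before the acidic α-vinyl centre can epimerise or move into conjugation.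

Step 13
Reactants: 24 (2R)-2-(prop-1-en-2-yl)pent-4-en-1-ol
Product: 25 (4R)-4-(iodomethyl)-5-methylhexa-1,5-diene
Conditions: I2, PPh3, imidazole, CH2Cl2, 0 °C
Reagents that add atoms: iodine, II
Why: Appel-type iodination by SN2 displacement at the primary carbon, which leaves the neighbouring stereocentre and both alkenes untouched.

Step 14
Reactants: 17 S-ethyl 2-[(2S,5S)-5-{2-[(4-methoxybenzyl)oxy]ethyl}-5-methyl-3-oxooxolan-2-yl]ethanethioate; 25 (4R)-4-(iodomethyl)-5-methylhexa-1,5-diene
Product: 27 (2S,5S)-5-{2-[(4-methoxybenzyl)oxy]ethyl}-5-methyl-2-[(4S)-2-oxo-4-(prop-1-en-2-yl)hept-6-en-1-yl]oxolan-3-one, via alkylzinc iodide 26 (not isolated)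
Conditions: 25 (2.5 equiv), Zn dust (activated with BrCH2CH2Br and Me3SiCl), LiCl, THF, 40 °C; then 17, PdCl2(PPh3)2 (5 mol %), toluene, rt
Reagents that add atoms: none
Why: Fukuyama coupling, in which zinc inserts into the primary C–I bond and the alkylzinc iodide transfers its alkyl group to the acylpalladium formed from the thioester, making C2–C3 and the C3 ketone while the C6 ketone, the ether and the alkenes are inert to the organozinc.

Step 15
Reactants: 27 (2S,5S)-5-{2-[(4-methoxybenzyl)oxy]ethyl}-5-methyl-2-[(4S)-2-oxo-4-(prop-1-en-2-yl)hept-6-en-1-yl]oxolan-3-one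
Product: 28 (2S,5S)-5-(2-hydroxyethyl)-5-methyl-2-[(4S)-2-oxo-4-(prop-1-en-2-yl)hept-6-en-1-yl]oxolan-3-one
Conditions: DDQ (1.3 equiv), CH2Cl2/pH 7 phosphate buffer (10:1), 0 °C
Reagents that add atoms: none
Why: Oxidative removal of the PMB ether (hydride abstraction from the electron-rich benzylic position, then hydrolysis), which in buffered medium should leave ketones and unactivated alkenes alone.

Step 16
Reactants: 28 (2S,5S)-5-(2-hydroxyethyl)-5-methyl-2-[(4S)-2-oxo-4-(prop-1-en-2-yl)hept-6-en-1-yl]oxolan-3-one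
Product: 29 2-[(2S,5S)-2-methyl-4-oxo-5-[(4S)-2-oxo-4-(prop-1-en-2-yl)hept-6-en-1-yl]oxolan-2-yl]acetaldehyde
Conditions: Dess–Martin periodinane, NaHCO3, CH2Cl2, 0 °C to rt
Reagents that add atoms: none
Why: Dess–Martin oxidation of the primary alcohol (through the open hydroxy ketone if a hemiketal with C6 forms), which stops at the aldehyde and avoids the base that would eliminate the ring oxygen.

Step 17
Reactants: 29 2-[(2S,5S)-2-methyl-4-oxo-5-[(4S)-2-oxo-4-(prop-1-en-2-yl)hept-6-en-1-yl]oxolan-2-yl]acetaldehyde; 30 methyl 2-(bromomethyl)acrylate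
Product: 32 methyl 4-hydroxy-5-[(2S,5S)-2-methyl-4-oxo-5-[(4S)-2-oxo-4-(prop-1-en-2-yl)hept-6-en-1-yl]oxolan-2-yl]-2-methylidenepentanoate (C4 epimers), via allylzinc bromide 31 (not isolated)
Conditions: 30 (1.3 equiv), Zn dust, THF/sat. aq. NH4Cl (4:1), 0 °C
Reagents that add atoms: none
Why: Aqueous Barbier allylation, in which the allylzinc should add to the aldehyde much faster than to either ketone and form C10–C11; the new carbinol centre is not controlled and is removed in step 18.

Step 18
Reactants: 32 methyl 4-hydroxy-5-[(2S,5S)-2-methyl-4-oxo-5-[(4S)-2-oxo-4-(prop-1-en-2-yl)hept-6-en-1-yl]oxolan-2-yl]-2-methylidenepentanoate (C4 epimers)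
Product: 33 methyl 5-[(2S,5S)-2-methyl-4-oxo-5-[(4S)-2-oxo-4-(prop-1-en-2-yl)hept-6-en-1-yl]oxolan-2-yl]-2-methylidene-4-oxopentanoate
Conditions: Dess–Martin periodinane, NaHCO3, CH2Cl2, 0 °C
Reagents that add atoms: none
Why: Dess–Martin oxidation of the secondary homoallylic alcohol under buffered neutral conditions should give the C10 ketone without drawing the 1,1-disubstituted alkene into conjugation.

Step 19
Reactants: 33 methyl 5-[(2S,5S)-2-methyl-4-oxo-5-[(4S)-2-oxo-4-(prop-1-en-2-yl)hept-6-en-1-yl]oxolan-2-yl]-2-methylidene-4-oxopentanoate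
Product: 34 methyl (1S,5E,8S,12S)-1-methyl-3,10,13-trioxo-8-(prop-1-en-2-yl)-15-oxabicyclo[10.2.1]pentadec-5-ene-5-carboxylate (the target; 1S,5S,8S in the numbering used here)
Conditions: second-generation Hoveyda–Grubbs catalyst (10 mol %), 1,4-benzoquinone (20 mol %), toluene (1 mM), 80 °C
Reagents that add atoms: none
Why: Ring-closing metathesis, in which the ruthenium alkylidene formed at the monosubstituted C13 alkene closes onto the 2-substituted acrylate with loss of ethene; the E enoate is the geometry expected for metathesis of 2-substituted acrylates and here puts C11 and C14 cis on the alkene, which a 14-membered ring accommodates, while the isopropenyl group has no productive ring to form.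

Compound list
1 | (S)-butane-1,3-diol | C[C@H](O)CCO | starting material
2 | (S)-4-[(4-methoxybenzyl)oxy]butan-2-ol | C[C@H](O)CCOCc1ccc(OC)cc1 | intermediate
3 | bromoacetic acid | OC(=O)CBr | starting material
4 | 2-{[(2S)-4-[(4-methoxybenzyl)oxy]butan-2-yl]oxy}acetic acid | C[C@@H](CCOCc1ccc(OC)cc1)OCC(=O)O | intermediate
5 | (R)-4-benzyloxazolidin-2-one | O=C1N[C@H](Cc2ccccc2)CO1 | starting material
6 | mixed anhydride of 4 with pivalic acid | C[C@@H](CCOCc1ccc(OC)cc1)OCC(=O)OC(=O)C(C)(C)C | intermediate (not isolated)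
7 | (4R)-4-benzyl-3-(2-{[(2S)-4-[(4-methoxybenzyl)oxy]butan-2-yl]oxy}acetyl)oxazolidin-2-one | C[C@@H](CCOCc1ccc(OC)cc1)OCC(=O)N1[C@H](Cc2ccccc2)COC1=O | intermediate
8 | prop-2-en-1-yl bromoacetate (allyl bromoacetate) | C=CCOC(=O)CBr | starting material
9 | sodium Z-enolate of 7 (O–Na cis to the alkoxy group) | [Na+].[O-]/C(=C\O[C@@H](C)CCOCc1ccc(OC)cc1)N1[C@H](Cc2ccccc2)COC1=O | intermediate (not isolated)
10 | prop-2-en-1-yl (3S)-4-[(4R)-4-benzyl-2-oxooxazolidin-3-yl]-3-{[(2S)-4-[(4-methoxybenzyl)oxy]butan-2-yl]oxy}-4-oxobutanoate | C=CCOC(=O)C[C@H](O[C@@H](C)CCOCc1ccc(OC)cc1)C(=O)N1[C@H](Cc2ccccc2)COC1=O | intermediate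
11 | peroxy acid corresponding to 12 (C(=O)OOH in place of CO2H) | C=CCOC(=O)C[C@H](O[C@@H](C)CCOCc1ccc(OC)cc1)C(=O)OO | intermediate (not isolated)
12 | (2S)-2-{[(2S)-4-[(4-methoxybenzyl)oxy]butan-2-yl]oxy}-4-oxo-4-(prop-2-en-1-yloxy)butanoic acid | C=CCOC(=O)C[C@H](O[C@@H](C)CCOCc1ccc(OC)cc1)C(=O)O | intermediate
13 | mixed anhydride of 12 with isobutyl hydrogen carbonate | C=CCOC(=O)C[C@H](O[C@@H](C)CCOCc1ccc(OC)cc1)C(=O)OC(=O)OCC(C)C | intermediate (not isolated)
14 | prop-2-en-1-yl (3S)-5-diazo-3-{[(2S)-4-[(4-methoxybenzyl)oxy]butan-2-yl]oxy}-4-oxopentanoate | C=CCOC(=O)C[C@H](O[C@@H](C)CCOCc1ccc(OC)cc1)C(=O)C=[N+]=[N-] | intermediate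
15 | prop-2-en-1-yl 2-[(2S,5S)-5-{2-[(4-methoxybenzyl)oxy]ethyl}-5-methyl-3-oxooxolan-2-yl]acetate | COc1ccc(COCC[C@@]2(C)CC(=O)[C@H](CC(=O)OCC=C)O2)cc1 | intermediate
16 | 2-[(2S,5S)-5-{2-[(4-methoxybenzyl)oxy]ethyl}-5-methyl-3-oxooxolan-2-yl]acetic acid | COc1ccc(COCC[C@@]2(C)CC(=O)[C@H](CC(=O)O)O2)cc1 | intermediate
17 | S-ethyl 2-[(2S,5S)-5-{2-[(4-methoxybenzyl)oxy]ethyl}-5-methyl-3-oxooxolan-2-yl]ethanethioate | COc1ccc(COCC[C@@]2(C)CC(=O)[C@H](CC(=O)SCC)O2)cc1 | intermediate
18 | 3-methylbut-2-enoyl chloride | CC(C)=CC(=O)Cl | starting material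
19 | lithium salt of 5 (N-lithiated) | [Li+].O=C1[N-][C@H](Cc2ccccc2)CO1 | intermediate (not isolated)
20 | (4R)-4-benzyl-3-(3-methylbut-2-enoyl)oxazolidin-2-one | CC(C)=CC(=O)N1[C@H](Cc2ccccc2)COC1=O | intermediate
21 | 3-iodoprop-1-ene (allyl iodide) | C=CCI | starting material
22 | sodium dienolate of 20 (O–Na cis to the isopropenyl group) | [Na+].[O-]/C(=C\C(C)=C)N1[C@H](Cc2ccccc2)COC1=O | intermediate (not isolated)
23 | (4R)-4-benzyl-3-[(2R)-2-(prop-1-en-2-yl)pent-4-enoyl]oxazolidin-2-one | C=CC[C@H](C(C)=C)C(=O)N1[C@H](Cc2ccccc2)COC1=O | intermediate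
24 | (2R)-2-(prop-1-en-2-yl)pent-4-en-1-ol | C=CC[C@H](C(C)=C)CO | intermediate
25 | (4R)-4-(iodomethyl)-5-methylhexa-1,5-diene | C=CC[C@H](C(C)=C)CI | intermediate
26 | [(2R)-2-(prop-1-en-2-yl)pent-4-en-1-yl]zinc iodide | C=CC[C@H](C(C)=C)C[Zn]I | intermediate (not isolated)
27 | (2S,5S)-5-{2-[(4-methoxybenzyl)oxy]ethyl}-5-methyl-2-[(4S)-2-oxo-4-(prop-1-en-2-yl)hept-6-en-1-yl]oxolan-3-one | COc1ccc(COCC[C@@]2(C)CC(=O)[C@H](CC(=O)C[C@@H](C(C)=C)CC=C)O2)cc1 | intermediate
28 | (2S,5S)-5-(2-hydroxyethyl)-5-methyl-2-[(4S)-2-oxo-4-(prop-1-en-2-yl)hept-6-en-1-yl]oxolan-3-one | OCC[C@@]1(C)CC(=O)[C@H](CC(=O)C[C@@H](C(C)=C)CC=C)O1 | intermediate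
29 | 2-[(2S,5S)-2-methyl-4-oxo-5-[(4S)-2-oxo-4-(prop-1-en-2-yl)hept-6-en-1-yl]oxolan-2-yl]acetaldehyde | O=CC[C@@]1(C)CC(=O)[C@H](CC(=O)C[C@@H](C(C)=C)CC=C)O1 | intermediate
30 | methyl 2-(bromomethyl)acrylate | COC(=O)C(=C)CBr | starting material
31 | [2-(methoxycarbonyl)prop-2-en-1-yl]zinc bromide | COC(=O)C(=C)C[Zn]Br | intermediate (not isolated)
32 | methyl 4-hydroxy-5-[(2S,5S)-2-methyl-4-oxo-5-[(4S)-2-oxo-4-(prop-1-en-2-yl)hept-6-en-1-yl]oxolan-2-yl]-2-methylidenepentanoate (C4 epimers) | COC(=O)C(=C)CC(O)C[C@@]1(C)CC(=O)[C@H](CC(=O)C[C@@H](C(C)=C)CC=C)O1 | intermediate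
33 | methyl 5-[(2S,5S)-2-methyl-4-oxo-5-[(4S)-2-oxo-4-(prop-1-en-2-yl)hept-6-en-1-yl]oxolan-2-yl]-2-methylidene-4-oxopentanoate | COC(=O)C(=C)CC(=O)C[C@@]1(C)CC(=O)[C@H](CC(=O)C[C@@H](C(C)=C)CC=C)O1 | intermediate
34 | methyl (1S,5E,8S,12S)-1-methyl-3,10,13-trioxo-8-(prop-1-en-2-yl)-15-oxabicyclo[10.2.1]pentadec-5-ene-5-carboxylate | C=C(C)[C@H]1C/C=C(/C(=O)OC)CC(=O)C[C@@]2(C)CC(=O)[C@H](CC(=O)C1)O2 | target

Total step count: 19 (steps 1–9 and 14–19 on the main line, steps 10–13 for the C1 building block).
Longest linear sequence: 15 steps (1–9, then 14–19).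

Steps most likely to fail

1. Step 7 (carbenoid insertion). The carbenoid may be diverted before it reaches C8–H: attack on the C3 ester carbonyl oxygen (six-membered carbonyl ylide), insertion into a C9–H bond, dimerisation or Wolff rearrangement. The fallback uses a more selective acceptor/acceptor carbenoid for the same bond; it sets out from acid 12 and returns at oxolanone 15. Acid 12 is activated with carbonyldiimidazole and homologated with Mg(O2CCH2CO2tBu)2 to the β-keto ester 6-tert-butyl 1-(prop-2-en-1-yl) (3S)-3-{[(2S)-4-[(4-methoxybenzyl)oxy]butan-2-yl]oxy}-4-oxohexanedioate F1. Diazo transfer with 4-acetamidobenzenesulfonyl azide and Et3N gives the corresponding 5-diazo-4-oxohexanedioate F2. Rh2(OAc)4 in CH2Cl2 at reflux should then insert into C8–H with retention to give tert-butyl (2S,5S)-2-{2-[(4-methoxybenzyl)oxy]ethyl}-2-methyl-4-oxo-5-[2-oxo-2-(prop-2-en-1-yloxy)ethyl]oxolane-3-carboxylate F3. Heating F3 in wet toluene releases tert-butanol through the acylketene, and the β-keto acid loses CO2 under neutral conditions to give 15.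

2. Step 19 (ring-closing metathesis). Ring closure may lose to oligomerisation through the monosubstituted alkene, the slow-reacting 2-substituted acrylate may not be engaged, ruthenium hydrides may move the 1,1-disubstituted alkene into conjugation with the C10 ketone, and the alkene geometry rests only on ring and substituent preferences. The fallback closes the ring before the C10 ketone exists; it sets out from alcohol 32 and returns at target 34. Silylation of 32 (Et3SiCl, imidazole, CH2Cl2) gives the triethylsilyl ether of 32 F4, which has no enolisable β,γ-unsaturated ketone. Metathesis under the conditions of step 19 should give the macrocyclic silyl ether (34 with C10 as a triethylsilyloxy-bearing carbon) F5. HF·pyridine in THF gives the macrocyclic C10 alcohol F6, and buffered Dess–Martin oxidation of F6 gives 34.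

3. Step 17 (Barbier allylation). Chemoselectivity may be lost through addition of the allylzinc to the C3 or C6 ketone, the γ-hydroxy ester may lactonise, or the β-alkoxy aldehyde may eliminate the ring oxygen. The fallback makes C10–C11 by acyl substitution instead of carbonyl addition; it sets out from aldehyde 29 and returns at triketone 33, bypassing 32. Pinnick oxidation of 29 (NaClO2, NaH2PO4, 2-methylbut-2-ene, t-BuOH/H2O) gives 2-[(2R,5S)-2-methyl-4-oxo-5-[(4S)-2-oxo-4-(prop-1-en-2-yl)hept-6-en-1-yl]oxolan-2-yl]acetic acid F7 (same spatial arrangement as 29; the descriptor changes by priority only). 1-Chloro-N,N,2-trimethylprop-1-en-1-amine in CH2Cl2 converts F7 under neutral conditions into the corresponding acid chloride F8. Stille-type acylation of methyl 2-[(tributylstannyl)methyl]acrylate with F8 and Pd(PPh3)4 in THF should then give 33 directly.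

Further compounds
F1 | step 7 | 6-tert-butyl 1-(prop-2-en-1-yl) (3S)-3-{[(2S)-4-[(4-methoxybenzyl)oxy]butan-2-yl]oxy}-4-oxohexanedioate | C=CCOC(=O)C[C@H](O[C@@H](C)CCOCc1ccc(OC)cc1)C(=O)CC(=O)OC(C)(C)C
F2 | step 7 | 6-tert-butyl 1-(prop-2-en-1-yl) (3S)-5-diazo-3-{[(2S)-4-[(4-methoxybenzyl)oxy]butan-2-yl]oxy}-4-oxohexanedioate | C=CCOC(=O)C[C@H](O[C@@H](C)CCOCc1ccc(OC)cc1)C(=O)C(=[N+]=[N-])C(=O)OC(C)(C)C
F3 | step 7 | tert-butyl (2S,5S)-2-{2-[(4-methoxybenzyl)oxy]ethyl}-2-methyl-4-oxo-5-[2-oxo-2-(prop-2-en-1-yloxy)ethyl]oxolane-3-carboxylate (C3 epimers) | COc1ccc(COCC[C@@]2(C)C(C(=O)OC(C)(C)C)C(=O)[C@H](CC(=O)OCC=C)O2)cc1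
F4 | step 19 | triethylsilyl ether of 32 (C4 epimers of the pentanoate) | COC(=O)C(=C)CC(O[Si](CC)(CC)CC)C[C@@]1(C)CC(=O)[C@H](CC(=O)C[C@@H](C(C)=C)CC=C)O1
F5 | step 19 | macrocyclic silyl ether: 34 with C10 as a triethylsilyloxy-bearing carbon (C10 epimers) | C=C(C)[C@H]1C/C=C(/C(=O)OC)CC(O[Si](CC)(CC)CC)C[C@@]2(C)CC(=O)[C@H](CC(=O)C1)O2
F6 | step 19 | macrocyclic alcohol: 34 with C10 as a carbinol (C10 epimers) | C=C(C)[C@H]1C/C=C(/C(=O)OC)CC(O)C[C@@]2(C)CC(=O)[C@H](CC(=O)C1)O2
F7 | step 17 | 2-[(2R,5S)-2-methyl-4-oxo-5-[(4S)-2-oxo-4-(prop-1-en-2-yl)hept-6-en-1-yl]oxolan-2-yl]acetic acid | OC(=O)C[C@@]1(C)CC(=O)[C@H](CC(=O)C[C@@H](C(C)=C)CC=C)O1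
F8 | step 17 | 2-[(2R,5S)-2-methyl-4-oxo-5-[(4S)-2-oxo-4-(prop-1-en-2-yl)hept-6-en-1-yl]oxolan-2-yl]acetyl chloride | ClC(=O)C[C@@]1(C)CC(=O)[C@H](CC(=O)C[C@@H](C(C)=C)CC=C)O1
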